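**Plan**

- Retrosynthetic cuts: the C1=C2 enol ether and the C5=C6 alkylidene butenolide go back to two hemiketals (C1–OH, C6–OH), the latter from a 2,3,4-trisubstituted furan by singlet oxygen. The esters are removed. The C8(O)–C9H2–C10(OH)CH3 triad is read as a tertiary aldol and cut at C8–C9 (together with O–C10) to a 3-furyl nitrile oxide and an isopropenyl group. Then C1–C10 (Grignard/lactone), C2–C3 (acetate dianion/epoxide) and C5–C6 (2-furyllithium/epoxide) are cut.
- Forward order: the furan (the later butenolide ring) is joined to the C4 epoxide, the chain is extended through a temporary γ-lactone to C1–C10–C9, and the ten-membered carbocycle and a temporary 2-isoxazoline close together in step 9. Oxidation at C1 then closes the 1,4-hemiketal (oxolane ring). At the end the furan becomes the hydroxybutenolide and a double dehydration gives the dihydrofuran and the alkylidene butenolide.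
- Enabling feature: C8 sits on C7, the β-carbon of the butenolide ring (O/C6/C7/C11/C12). Carried as a furan, this ring makes C8 an aryl-type nitrile oxide shielded by two ortho groups. C10 is a methyl-bearing tertiary carbinol next to the ketone-level C1, so C9=C10 can be the alkene of an isopropenyl carbinol whose C1–OH binds magnesium.
- Stereochemistry: C4 comes from (S)-2-methylglycidol (no bond to it is ever broken). A temporary C1 carbinol is set by CBS reduction. C10 is set from C1 in the chelate-directed cycloaddition. C8 is set from C10 by 1,3-syn reduction. The C5=C6 geometry is enforced by the ring.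

Key step: step 9

Remark: locants C1–C15 follow germacranolide numbering (C1=C2 enol ether, C4 and C10 the oxygenated quaternary carbons, C8 the ester carbinol, C12 the lactone carbonyl, C13 the acetoxymethyl carbon); (S)-2-methylglycidol and furan-3,4-diyldimethanol are taken as commercial; TBS = tert-butyldimethylsilyl.

**Step 1**
Reactants: 1 (S)-2-methylglycidol
Product: 2 [(2R)-2-methyloxiran-2-yl]methyl 4-methylbenzenesulfonate
Conditions: TsCl (1.1 equiv), Et3N (1.5 equiv), 4-(dimethylamino)pyridine (5 mol %), CH2Cl2, 0 °C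
Reagents that add atoms: 4-methylbenzenesulfonyl chloride, Cc1ccc(cc1)S(Cl)(=O)=O
Why: O-sulfonylation of the primary alcohol with a sulfonyl chloride and amine base leaves the epoxide and the quaternary stereocenter untouched (the descriptor changes from S to R only through the priority rules).

**Step 2**
Reactants: 3 furan-3,4-diyldimethanol
Product: 4 [4-(TBS-oxymethyl)furan-3-yl]methanol
Conditions: NaH (1.0 equiv), THF, 0 °C; tBuMe2SiCl (1.0 equiv), 0 → 25 °C
Reagents that add atoms: tert-butyl(chloro)dimethylsilane, CC(C)(C)[Si](C)(C)Cl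
Why: monosilylation of a symmetrical diol through its sparingly soluble monosodium alkoxide should give the mono-silyl ether selectively; no stereocenter is involved.

**Step 3**
Reactants: 4 [4-(TBS-oxymethyl)furan-3-yl]methanol; 2 [(2R)-2-methyloxiran-2-yl]methyl 4-methylbenzenesulfonate
Product: 6 {4-(TBS-oxymethyl)-2-{[(2R)-2-methyloxiran-2-yl]methyl}furan-3-yl}methanol, via hydroxy tosylate 5 (not isolated)
Conditions: nBuLi (2.1 equiv), THF, −78 → 0 °C; then 2 (1.0 equiv), BF3·OEt2 (2.2 equiv), −78 °C; then 2 M NaOH, 25 °C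
Reagents that add atoms: none
Why: alkoxide-directed ortho-lithiation puts lithium on the furan carbon next to the CH2OLi group, the 2-furyllithium opens the BF3-activated epoxide of 2 at its CH2 carbon (SN2 epoxide opening by an organolithium), and hydroxide then closes the tertiary alkoxide onto the CH2OTs carbon to the transposed epoxide, so that no bond to the quaternary carbon (the future C4) is broken and its configuration is kept.

**Step 4**
Reactants: 6 {4-(TBS-oxymethyl)-2-{[(2R)-2-methyloxiran-2-yl]methyl}furan-3-yl}methanol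
Product: 8 (5S)-5-{[3-(hydroxymethyl)-4-(TBS-oxymethyl)furan-2-yl]methyl}-5-methyloxolan-2-one, via hydroxy acid 7 (not isolated)
Conditions: AcOH (3 equiv), LiN(iPr)2 (7 equiv), THF, 0 → 45 °C; then aq. HCl to pH 3, 25 °C
Reagents that add atoms: acetic acid (used as its dilithio dianion), CC(=O)O
Why: SN2 opening of the terminal epoxide at CH2 by the dianion of acetic acid (carboxylic acid dianion alkylation) gives a γ-hydroxy acid whose tertiary alcohol lactonizes on acidification, C4 again being untouched.

**Step 5**
Reactants: 8 (5S)-5-{[3-(hydroxymethyl)-4-(TBS-oxymethyl)furan-2-yl]methyl}-5-methyloxolan-2-one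
Product: 9 (6S)-6-hydroxy-7-[3-(hydroxymethyl)-4-(TBS-oxymethyl)furan-2-yl]-2,6-dimethylhept-1-en-3-one
Conditions: CH2=C(CH3)MgBr (2.3 equiv), THF, −78 → −40 °C
Reagents that add atoms: isopropenylmagnesium bromide, C=C(C)[Mg]Br
Why: mono-addition of a Grignard reagent to a γ-lactone at low temperature (lactone to hydroxy ketone; the first equivalent is consumed by the free hydroxyl and over-addition is suppressed in the cold) should give the γ-hydroxy isopropenyl ketone.

**Step 6**
Reactants: 9 (6S)-6-hydroxy-7-[3-(hydroxymethyl)-4-(TBS-oxymethyl)furan-2-yl]-2,6-dimethylhept-1-en-3-one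
Product: 10 (3S,6S)-7-[3-(hydroxymethyl)-4-(TBS-oxymethyl)furan-2-yl]-2,6-dimethylhept-1-ene-3,6-diol
Conditions: (R)-Me-CBS oxazaborolidine [(3aR)-1-methyl-3,3-diphenyltetrahydro-1H,3H-pyrrolo[1,2-c][1,3,2]oxazaborole] (30 mol %), catecholborane (3 equiv), toluene, −78 °C
Reagents that add atoms: none
Why: Corey–Bakshi–Shibata reduction, in which the (R)-oxazaborolidine binds the ketone with the α-branched isopropenyl group as the large substituent and delivers hydride to one face, should set the temporary (S)-carbinol at C1, while catecholborane at −78 °C does not hydroborate the alkene.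

**Step 7**
Reactants: 10 (3S,6S)-7-[3-(hydroxymethyl)-4-(TBS-oxymethyl)furan-2-yl]-2,6-dimethylhept-1-ene-3,6-diol
Product: 11 2-[(2S,5S)-2,5-dihydroxy-2,6-dimethylhept-6-en-1-yl]-4-(TBS-oxymethyl)furan-3-carbaldehyde
Conditions: 2,2,6,6-tetramethylpiperidin-1-oxyl (10 mol %), PhI(OAc)2 (1.1 equiv), CH2Cl2, 25 °C
Reagents that add atoms: none
Why: oxoammonium (TEMPO) oxidation with PhI(OAc)2 as terminal oxidant is selective for the primary furylmethanol over the secondary allylic and the tertiary alcohol and stops at the aldehyde.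

**Step 8**
Reactants: 11 2-[(2S,5S)-2,5-dihydroxy-2,6-dimethylhept-6-en-1-yl]-4-(TBS-oxymethyl)furan-3-carbaldehyde
Product: 12 2-[(2S,5S)-2,5-dihydroxy-2,6-dimethylhept-6-en-1-yl]-4-(TBS-oxymethyl)furan-3-carbaldehyde oxime
Conditions: NH2OH·HCl (1.2 equiv), NaOAc (1.5 equiv), EtOH/H2O, 25 °C
Reagents that add atoms: hydroxylamine hydrochloride, Cl.NO
Why: condensation of the aldehyde with hydroxylamine (oxime formation) gives the aldoxime, the E/Z ratio being without consequence.

**Step 9**
Reactants: 12 2-[(2S,5S)-2,5-dihydroxy-2,6-dimethylhept-6-en-1-yl]-4-(TBS-oxymethyl)furan-3-carbaldehyde oxime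
Product: 15 (1S,4S,10R)-isoxazoline cycloadduct [ten-membered carbocycle C1–C10 fused at C6–C7 to the furan (C11–CH2OTBS, C12–H); 2-isoxazoline bridging C8 (C=N) and C10 (O); 1-OH; 4-OH; methyls on C4 and C10], via hydroximoyl chloride 13 (not isolated), via nitrile oxide 14 (not isolated)
Conditions: N-chlorosuccinimide (1.05 equiv), pyridine (cat.), CHCl3, 0 → 25 °C; then added over 12 h to iPrOMgBr [from EtMgBr (5 equiv) and iPrOH (5.5 equiv)] in CH2Cl2, 0 → 25 °C, final 2 mM
Reagents that add atoms: none
Why: Proposed new method: N-chlorosuccinimide converts the aldoxime into hydroximoyl chloride 13, which iPrOMgBr dehydrochlorinates to the 3-furyl nitrile oxide 14 while the C1 and C4 hydroxyls are held as magnesium alkoxides, and the dipole then adds in a concerted [3+2] fashion across the isopropenyl C9=C10 bond, forming C8–C9 and O–C10 together. The closest known reaction types are the magnesium-alkoxide-directed nitrile oxide cycloaddition to allylic alcohols (intermolecular, including 2-methylallylic alcohols that give tertiary C–O centers) and the intramolecular nitrile oxide cycloaddition that closes large rings as bridged isoxazolines; their combination in a ten-membered ring closure is new. Two rings close at once: the 2-isoxazoline by the cycloaddition itself, and the ten-membered carbocycle C1–C10 (fused to the furan at C6–C7) through the C8–C9 bond in the bridged mode, that is, dipole carbon to the terminal CH2 (C9) and dipole oxygen to the fully substituted C10. The new stereocenter C10 is controlled by the temporary C1 carbinol: divalent magnesium bridges the C1 alkoxide and the nitrile oxide oxygen, the C2–C7 tether can only reach C8 when C2 lies over the alkene (inside position), so the chelated C1–O bond lies outside and the dipole oxygen is delivered to the C10 face that turns (1S) into (10R). The step needs regioselectivity, which the 1,1-disubstituted alkene secures electronically and sterically; ring closure in preference to furoxan formation, which high dilution and the two ortho substituents flanking the nitrile oxide on the furan secure; and facial selectivity, which the chelate secures.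

**Step 10**
Reactants: 15 (1S,4S,10R)-isoxazoline cycloadduct
Product: 17 (1R,4S,10R)-1-hydroxy-1,4-epoxide [hemiketal; oxolane oxygen bridging C1 and C4 of the isoxazoline-bridged, furan-fused ring; 13-OTBS], via hydroxy ketone 16 (not isolated)
Conditions: Dess–Martin periodinane (1.5 equiv), pyridine, CH2Cl2, 0 → 25 °C
Reagents that add atoms: none
Why: Dess–Martin oxidation of the only secondary alcohol gives the C1 ketone, which the C4 hydroxyl should capture at once as the five-membered hemiketal (γ-hydroxy ketone ring closure), the configuration of the new bridgehead C1 being dictated by the ring.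

**Step 11**
Reactants: 17 (1R,4S,10R)-1-hydroxy-1,4-epoxide, 13-OTBS
Product: 19 (1R,4S,10R)-13-acetoxy-1-hydroxy-1,4-epoxide (isoxazoline still bridging C8/C10), via alcohol 18 (not isolated)
Conditions: Bu4NF (1.2 equiv), AcOH (1.2 equiv), THF, 0 °C; then Ac2O (3 equiv), pyridine, 25 °C
Reagents that add atoms: acetic anhydride, CC(=O)OC(C)=O
Why: fluoride-mediated cleavage of the silyl ether and acetylation of the liberated primary alcohol in the same flask exchange the protecting group for the acetate of the target, the hemiketal hydroxyl not being acylated without an acyl-transfer catalyst.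

**Step 12**
Reactants: 19 (1R,4S,10R)-13-acetoxy-1-hydroxy-1,4-epoxide isoxazoline
Product: 21 (1R,4S,10R)-13-acetoxy-1,10-dihydroxy-1,4-epoxy 8-ketone (3-furyl ketone), via imine 20 (not isolated)
Conditions: H2 (1 atm), Raney nickel (Ni), B(OH)3 (3 equiv), MeOH/H2O 5:1, 25 °C
Reagents that add atoms: water, O
Why: hydrogenolysis of the isoxazoline N–O bond over Raney nickel and boric-acid-promoted hydrolysis of the resulting β-hydroxy imine (isoxazoline-to-aldol unmasking) give the β-hydroxy ketone with the C10–O bond and configuration unchanged.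

**Step 13**
Reactants: 21 (1R,4S,10R)-13-acetoxy-1,10-dihydroxy-1,4-epoxy 8-ketone
Product: 23 (1R,4S,8S,10R)-13-acetoxy-1,4-epoxy-1,8,10-triol, via boron chelate 22 (not isolated)
Conditions: Et2BOMe (1.2 equiv), THF/MeOH 4:1, −78 °C; NaBH4 (1.5 equiv), −78 °C; then MeOH, evaporate
Reagents that add atoms: none
Why: Narasaka–Prasad reduction, in which boron links the C10 hydroxyl to the C8 carbonyl and borohydride attacks the chelate from outside, should give the 1,3-syn diol, that is (8S) from (10R).

**Step 14**
Reactants: 23 (1R,4S,8S,10R)-13-acetoxy-1,4-epoxy-1,8,10-triol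
Product: 24 8-O-methacrylate of 23
Conditions: methacrylic anhydride (1.5 equiv), Et3N (3 equiv), 4-(dimethylamino)pyridine (10 mol %), CH2Cl2, 0 °C
Reagents that add atoms: methacrylic anhydride, C=C(C)C(=O)OC(=O)C(C)=C
Why: acyl-transfer-catalysed esterification with the anhydride (Steglich-type acylation) should esterify the secondary C8 alcohol and leave the tertiary C10 and hemiketal C1 hydroxyls free.

**Step 15**
Reactants: 24 8-O-methacrylate
Product: 26 (1R,4S,8S,10R)-13-acetoxy-1,6,10-trihydroxy-8-methacryloyloxy-1,4-epoxygermacr-7(11)-en-6,12-olide (γ-hydroxybutenolide, C6 epimers), via endoperoxide 25 (not isolated)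
Conditions: O2, visible light, 5,10,15,20-tetraphenylporphyrin (1 mol %), iPr2NEt (2 equiv), CH2Cl2, −78 °C
Reagents that add atoms: dioxygen, O=O
Why: [4+2] cycloaddition of singlet oxygen to the trisubstituted furan and base-induced Kornblum–DeLaMare fragmentation of the endoperoxide at its only C–H (C12) give the γ-hydroxybutenolide with C12 as the carbonyl carbon, the electron-poor methacrylate being inert to singlet oxygen.

**Step 16**
Reactants: 26 γ-hydroxybutenolide
Product: 28 (4S,8S,10R)-13-acetoxy-10-hydroxy-8-(2-methylprop-2-enoyloxy)-1,4-epoxygermacra-1,5E,7(11)-trien-6,12-olide (the target), via bis(trifluoroacetate) 27 (not isolated)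
Conditions: (CF3CO)2O (4 equiv), Et3N (8 equiv), CH2Cl2, −40 → 0 °C
Reagents that add atoms: none
Why: trifluoroacetylation of the two hemiketal hydroxyls (C1 and C6), ionization to oxocarbenium ions and loss of the C2 and C5 protons (E1 dehydration of hemiketals) should give the enol ether and the alkylidene butenolide, whose C5=C6 geometry is forced by the nine-membered oxa-bridged ring, while the tertiary C10 alcohol cannot ionize next to the ketal carbon.

**Compound list**

1 | (S)-2-methylglycidol, [(2S)-2-methyloxiran-2-yl]methanol | C[C@]1(CO)CO1 | starting material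
2 | [(2R)-2-methyloxiran-2-yl]methyl 4-methylbenzenesulfonate | C[C@]1(COS(=O)(=O)c2ccc(C)cc2)CO1 | intermediate
3 | furan-3,4-diyldimethanol | OCc1cocc1CO | starting material
4 | [4-(TBS-oxymethyl)furan-3-yl]methanol | OCc1cocc1CO[Si](C)(C)C(C)(C)C | intermediate
5 | (2R)-2-hydroxy-3-[3-(hydroxymethyl)-4-(TBS-oxymethyl)furan-2-yl]-2-methylpropyl 4-methylbenzenesulfonate | OCc1c(C[C@@](C)(O)COS(=O)(=O)c2ccc(C)cc2)occ1CO[Si](C)(C)C(C)(C)C | intermediate
6 | {4-(TBS-oxymethyl)-2-{[(2R)-2-methyloxiran-2-yl]methyl}furan-3-yl}methanol | OCc1c(C[C@]2(C)CO2)occ1CO[Si](C)(C)C(C)(C)C | intermediate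
7 | (4S)-4-hydroxy-5-[3-(hydroxymethyl)-4-(TBS-oxymethyl)furan-2-yl]-4-methylpentanoic acid | OCc1c(C[C@@](C)(O)CCC(O)=O)occ1CO[Si](C)(C)C(C)(C)C | intermediate
8 | (5S)-5-{[3-(hydroxymethyl)-4-(TBS-oxymethyl)furan-2-yl]methyl}-5-methyloxolan-2-one | OCc1c(C[C@]2(C)CCC(=O)O2)occ1CO[Si](C)(C)C(C)(C)C | intermediate
9 | (6S)-6-hydroxy-7-[3-(hydroxymethyl)-4-(TBS-oxymethyl)furan-2-yl]-2,6-dimethylhept-1-en-3-one | OCc1c(C[C@@](C)(O)CCC(=O)C(C)=C)occ1CO[Si](C)(C)C(C)(C)C | intermediate
10 | (3S,6S)-7-[3-(hydroxymethyl)-4-(TBS-oxymethyl)furan-2-yl]-2,6-dimethylhept-1-ene-3,6-diol | OCc1c(C[C@@](C)(O)CC[C@H](O)C(C)=C)occ1CO[Si](C)(C)C(C)(C)C | intermediate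
11 | 2-[(2S,5S)-2,5-dihydroxy-2,6-dimethylhept-6-en-1-yl]-4-(TBS-oxymethyl)furan-3-carbaldehyde | O=Cc1c(C[C@@](C)(O)CC[C@H](O)C(C)=C)occ1CO[Si](C)(C)C(C)(C)C | intermediate
12 | oxime of 11 | ON=Cc1c(C[C@@](C)(O)CC[C@H](O)C(C)=C)occ1CO[Si](C)(C)C(C)(C)C | intermediate
13 | N-hydroxy furan-3-carboximidoyl chloride derived from 12 | ON=C(Cl)c1c(C[C@@](C)(O)CC[C@H](O)C(C)=C)occ1CO[Si](C)(C)C(C)(C)C | intermediate
14 | furan-3-carbonitrile oxide derived from 13 | [O-][N+]#Cc1c(C[C@@](C)(O)CC[C@H](O)C(C)=C)occ1CO[Si](C)(C)C(C)(C)C | intermediate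
15 | (1S,4S,10R)-isoxazoline cycloadduct (C8=N–O–C10 bridge; furan at C6/C7/C11/C12; 1,4-diol; 13-OTBS) | C[C@]12CC(=NO1)c3c(C[C@@](C)(O)CC[C@@H]2O)occ3CO[Si](C)(C)C(C)(C)C | intermediate
16 | (4S,10R)-4-hydroxy 1-ketone of 15 | C[C@]12CC(=NO1)c3c(C[C@@](C)(O)CCC2=O)occ3CO[Si](C)(C)C(C)(C)C | intermediate
17 | (1R,4S,10R)-1-hydroxy-1,4-epoxide (hemiketal) of the isoxazoline-bridged furan, 13-OTBS | C[C@]12CC(=NO1)c3c(C[C@]4(C)CC[C@@]2(O)O4)occ3CO[Si](C)(C)C(C)(C)C | intermediate
18 | 13-alcohol of 17 | C[C@]12CC(=NO1)c3c(C[C@]4(C)CC[C@@]2(O)O4)occ3CO | intermediate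
19 | 13-acetate of 18 | C[C@]12CC(=NO1)c3c(C[C@]4(C)CC[C@@]2(O)O4)occ3COC(C)=O | intermediate
20 | (1R,4S,10R)-13-acetoxy-1,10-dihydroxy-1,4-epoxy 8-imine | C[C@@]1(O)CC(=N)c2c(C[C@]3(C)CC[C@@]1(O)O3)occ2COC(C)=O | intermediate
21 | (1R,4S,10R)-13-acetoxy-1,10-dihydroxy-1,4-epoxy 8-ketone | C[C@@]1(O)CC(=O)c2c(C[C@]3(C)CC[C@@]1(O)O3)occ2COC(C)=O | intermediate
22 | 10-O-diethylboryl chelate of 21 | C[C@@]1(OB(CC)CC)CC(=O)c2c(C[C@]3(C)CC[C@@]1(O)O3)occ2COC(C)=O | intermediate
23 | (1R,4S,8S,10R)-13-acetoxy-1,4-epoxy-1,8,10-triol | C[C@@]1(O)C[C@H](O)c2c(C[C@]3(C)CC[C@@]1(O)O3)occ2COC(C)=O | intermediate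
24 | 8-O-methacrylate of 23 | C[C@@]1(O)C[C@H](OC(=O)C(C)=C)c2c(C[C@]3(C)CC[C@@]1(O)O3)occ2COC(C)=O | intermediate
25 | furan 6,12-endoperoxide of 24 | C[C@@]1(O)C[C@H](OC(=O)C(C)=C)C2=C(COC(C)=O)C4OOC2(O4)C[C@]3(C)CC[C@@]1(O)O3 | intermediate
26 | (1R,4S,8S,10R)-13-acetoxy-1,6,10-trihydroxy-8-methacryloyloxy-1,4-epoxygermacr-7(11)-en-6,12-olide | C[C@@]1(O)C[C@H](OC(=O)C(C)=C)C2=C(COC(C)=O)C(=O)OC2(O)C[C@]3(C)CC[C@@]1(O)O3 | intermediate
27 | 1,6-bis(trifluoroacetate) of 26 | C[C@@]1(O)C[C@H](OC(=O)C(C)=C)C2=C(COC(C)=O)C(=O)OC2(OC(=O)C(F)(F)F)C[C@]3(C)CC[C@@]1(OC(=O)C(F)(F)F)O3 | intermediate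
28 | (4S,8S,10R)-13-acetoxy-10-hydroxy-8-(2-methylprop-2-enoyloxy)-1,4-epoxygermacra-1,5E,7(11)-trien-6,12-olide | C=C(C)C(=O)O[C@H]1C[C@@](C)(O)C2=CC[C@@](C)(/C=C3/OC(=O)C(COC(C)=O)=C31)O2 | target

**Step count and risks**

Total steps: 16. Longest linear sequence: 15 steps (steps 2–16, from furan-3,4-diyldimethanol 3); step 1 is the only side branch.

Steps most likely to fail:

Step 9 (Proposed new method). Oligomerization or furoxan formation may outrun closure of the strained ten-membered ring under the basic magnesium conditions, or the chelate may fail to control the face. The fallback uses known chemistry and sets out from hydroxy enone 9, before the carbinol is made. Oxidation with 2,2,6,6-tetramethylpiperidin-1-oxyl/PhI(OAc)2 should give keto aldehyde F1. NH2OH·HCl/NaOAc (1.0 equiv, 0 °C, aldehyde-selective) should give enone oxime F2. Slow addition of F2 to aqueous NaOCl/CH2Cl2 at high dilution generates nitrile oxide F3 without magnesium. F3 should add intramolecularly to the now electron-poor isopropenyl ketone, a classical intramolecular nitrile oxide cycloaddition to an α,β-unsaturated carbonyl dipolarophile, in which the 5-acyl-5-methyl regiochemistry is enforced electronically. This gives hydroxy ketone 16 and hence hemiketal 17, where the route is rejoined. C10 is then set by substrate control and its epimers are separated at 17. Steps 6 and 10 are not needed on this path.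

Step 16. Acylation and elimination of the tertiary C10 hydroxyl may compete with the two hemiketal dehydrations under the acylating conditions, or the enol ether may be lost by rehydration on work-up. The fallback sets out from 26. MeOH with pyridinium 4-methylbenzenesulfonate (cat.) should convert both hemiketals into bis(methyl ketal) F5. Me3SiOSO2CF3/iPr2NEt (CH2Cl2, −78 → 0 °C), a silyl-triflate-induced elimination of methanol from ketals to enol ethers, silylates the C10 hydroxyl in the same flask, so that it cannot leave, and should give 10-O-trimethylsilyl ether F6 of the target. Bu4NF/AcOH (THF, 0 °C) then removes the silyl group and the route comes back at 28.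

Step 13. Hydride may attack the wrong face of the C8 ketone if the ring conformation overrides the boron chelate (poor or reversed 1,3-induction). The fallback sets out from 21. Evans–Saksena reduction with Me4NBH(OAc)3 (MeCN/AcOH, −30 °C), which delivers hydride intramolecularly from the C10-bound borohydride, should give the 1,3-anti product, (8R)-diol F4. Mitsunobu esterification of F4 with methacrylic acid (PPh3, diisopropyl azodicarboxylate, THF, 0 °C) then inverts C8 and installs the ester in one operation, so that the route is rejoined at 24.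

Further compounds
F1 | step 9 | 2-[(2S)-2-hydroxy-2,6-dimethyl-5-oxohept-6-en-1-yl]-4-(TBS-oxymethyl)furan-3-carbaldehyde | O=Cc1c(C[C@@](C)(O)CCC(=O)C(C)=C)occ1CO[Si](C)(C)C(C)(C)C
F2 | step 9 | oxime of F1 | ON=Cc1c(C[C@@](C)(O)CCC(=O)C(C)=C)occ1CO[Si](C)(C)C(C)(C)C
F3 | step 9 | furan-3-carbonitrile oxide derived from F2 | [O-][N+]#Cc1c(C[C@@](C)(O)CCC(=O)C(C)=C)occ1CO[Si](C)(C)C(C)(C)C
F4 | step 13 | (1R,4S,8R,10R)-13-acetoxy-1,4-epoxy-1,8,10-triol (8-epimer of 23) | C[C@@]1(O)C[C@@H](O)c2c(C[C@]3(C)CC[C@@]1(O)O3)occ2COC(C)=O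
F5 | step 16 | 1,6-bis(methyl ketal) of 26 | C[C@@]1(O)C[C@H](OC(=O)C(C)=C)C2=C(COC(C)=O)C(=O)OC2(OC)C[C@]3(C)CC[C@@]1(OC)O3
F6 | step 16 | 10-O-trimethylsilyl ether of 28 | C=C(C)C(=O)O[C@H]1C[C@@](C)(O[Si](C)(C)C)C2=CC[C@@](C)(/C=C3/OC(=O)C(COC(C)=O)=C31)O2
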